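## Structural features

The target 31 is an achiral, open-chain heptaphenyl hexaether. Seven benzene rings (A to G) are joined only through six diaryl ether oxygens and carry eighteen free phenolic hydroxyls. There is no stereocentre, so no adjacent stereocentres need to be considered.

Ring A is a 2,4,6-trihydroxyphenoxy end (ether carbon A1) and ring G a 3,4,5-trihydroxyphenoxy end (ether carbon G1). Rings B, D and F are para-linked (oxygens at positions 1 and 4, hydroxyls at 3 and 5). Rings C and E are ortho-linked (oxygens at positions 1 and 6, hydroxyls at 3, 4 and 5). The ether bonds are A1–O–B1, B4–O–C1, C6–O–D1, D4–O–E1, E6–O–F1 and F4–O–G1.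

The fragile elements are the free pyrogallol-type rings C, E and G and the very electron-rich ring A, which are oxidised by air, especially in base. The many identical functions also turn any incomplete step into a separation problem.

The real difficulty is the regiocontrolled construction of six electron-rich diaryl ethers. Four ether carbons (A1, B4, D4, F4) lie between two ortho oxygens, and two (C6, E6) lie between an oxygen and an aryloxy group. This pattern is poorly suited to copper-mediated coupling.

The key step exploits one feature. On each of rings A to F, two hydroxyls stand ortho or para to exactly one ether carbon of that ring: A2/A6 to A1, B3/B5 to B4, C5 (ortho) and C3 (para) to C6, D3/D5 to D4, E5/E3 to E6, F3/F5 to F4. Formyl groups at these twelve carbons turn that ether carbon into an SNAr electrophile and are afterwards converted into the hydroxyls by carbon-to-oxygen migration. The six remaining oxygens (A4, C4, E4, G3, G4, G5) are not activating positions and are carried as benzyl ethers.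

## Logic of the disconnections

**31 back to 29.** The last cuts are the six benzylic C–O bonds (31 to 30) and the twelve formyl–oxygen ester bonds (30 to 29). They come last because 31 is the only air-sensitive compound of the route. The gain is that all eighteen oxygens travel as two robust group types. The forward steps must avoid phenoxides: formates are removed under acid, and hydrogenolysis must be complete at all six sites.

**29 back to 28.** Twelve aryl C–O bonds are traced back to twelve aryl C–CHO bonds. This turns every hydroxyl that is ortho or para to an ether carbon into a group that activated the formation of that ether. The gain is that 28 contains only aldehydes, ethers and benzyl groups and can be assembled without metal catalysis. The forward step must give aryl migration at all twelve sites in one operation without attack on the rings.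

**28 back to 27 and 10.** The A1–O bond is cut, with the fluoride on A1 between two formyl groups and the phenol on B1. Ring A then arrives with its final benzyl ether, and no unmasking follows. The phenoxide of 27 must displace fluoride faster than it attacks any formyl-activated ether carbon of another chain.

**27, 23 and 19 back to 25, 21 and 3, each with 9.** The B4–O, D4–O and F4–O bonds are cut the same way. The oxygen para to fluorine in 9 is masked as a cyclic acetal, which appears in 26, 22 and 18 and is hydrolysed in the same step. One block serves three rings. The mask must resist carbonate and fluoride and leave under acid that spares benzyl ethers and aldehydes.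

**25 and 21 back to 23 and 19, each with 17.** The C6–O and E6–O bonds are cut, with fluoride on the carbon that has one ortho and one para formyl group. The neighbouring oxygen is masked as the same acetal, which appears in 24 and 20. One block serves both ortho-linked rings and already carries the C4/E4 benzyl ether. The fluoride of 17 is flanked on both sides, so the forward coupling depends on an unhindered phenoxide.

**9 and 10 back to 4.** The acetal and benzyl C–O bonds lead to the common phenol 8, its silyl ether 7, and then by cutting both aryl–CHO bonds to 5 and 4. Fluorine is the only ortho-directing group left once a bulky silyl ether shields the positions next to oxygen. Both formyl groups must be introduced ortho to fluorine, and the free phenol of 8 must never be ionised next to its own activated fluoride.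

**17 back to 11.** The two aryl–CHO bonds are reduced to hydroxymethyl groups (16), the benzyl ether is cut (15), the two aryl–CH2OH bonds are removed (14), and the phenol oxygen is traced to a formyl group (12, then 11). In 11 the two oxygen sites of the ring are differentiated from the start: one is a phenol and the other is still a carbon. This allows the acetal to be placed unambiguously on the oxygen next to fluorine. The hydroxymethylation must go to both positions ortho to the phenol, one of which is next to fluorine.

**3 back to 1.** The aryl C–O bond of the ring G phenol is traced to the aryl–CHO bond of 1. This is the same oxidation as the key step on a single site.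

## Other disconnections considered

**Alternative 1:** The cut is the doubly flanked F4–O–G1 ether, formed inside a temporary ring.

- **Forward step:** The pyrogallol monoester A1 would be treated with base. The central phenoxide of ring F would displace the fluoride ortho to the ester carbonyl and close the seven-membered lactone-ether ring of depsidone A2. Lactone opening and loss of the carboxyl carbon would then leave the ether.
- **In favour:** Intramolecular delivery fixes the bond at the central oxygen and tells the three pyrogallol oxygens apart without protecting groups. All oxygens are already at their final oxidation level. The bromine para to the new ether is a handle for the next ring.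
- **Against:** The fluoride has only one ortho carbonyl activator and a para methoxy group working against it. Acyl migration between the pyrogallol oxygens competes under base. The tether carbon must be removed by protodecarboxylation. The device solves one of four flanked ethers per cycle of esterification, closure, opening and decarboxylation. The methyl ethers demand an exhaustive Lewis-acid demethylation at the end.
- **Comparison:** On structure, it is the equal of the chosen plan for one hindered ether, and better in needing no late oxidation. On mechanism, both are SNAr, but the chosen fluorides carry two carbonyl activators. On step economy, it is clearly worse: roughly four steps per hindered ether, against two operations for all twelve activating groups.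

**Alternative 2:** The cut goes through ring C itself (its C5–C6 bond), with the B4–O–C1 ether already present on a vinyl carbon.

- **Forward step:** Heating cyclobutenone A3 would open the four-membered ring to a dienylketene. A 6π electrocyclisation and tautomerisation would give hydroquinone A4.
- **In favour:** The pentaoxygenated ring is assembled with every oxygen placed by construction. The flanked B4 ether is made as an enol ether before the ring exists. Here the alternative is better than any aryl coupling, the chosen one included, because no substitution at a crowded aromatic carbon is needed. The conditions are neutral and thermal.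
- **Against:** A4 has two free hydroxyls. The hindered one, next to the aryloxy group, must later be arylated by an unactivated ring D carbon. The sequence has to be run twice, for rings C and E. A4 is an air-sensitive hydroquinone. Methyl, isopropyl and silyl groups require Lewis acids at the end.
- **Comparison:** On structure, it is better for rings C and E alone and of no help for the other ethers. On mechanism, the pericyclic cascade is as predictable as the SNAr chemistry and is its equal. On step economy, it is worse, since four ethers still need separate solutions.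

**Alternative 3:** The cut removes both ethers of ring D (C6–O–D1 and D4–O–E1) and joins two trimers.

- **Forward step:** The cationic cyclopentadienyl complex of divalent ruthenium A5 would react first with the phenoxide of trimer A6 at its unhindered chloride. It would then react with the phenoxide of trimer A7 at the chloride between two methoxy groups. Photolysis in acetonitrile would release A8.
- **In favour:** The convergence (three plus one plus three rings) gives a much shorter longest linear sequence than the linear chain chosen here. On this point the alternative is better. The π-complex activates an electron-rich chloroarene, so no auxiliary carbon and no late oxidation are needed.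
- **Against:** A6 and A7 themselves contain three flanked ethers that must be made by some other means. The order of the two displacements rests on sterics alone, and an error gives constitutional isomers that are hard to separate. The second displacement joins a hindered phenoxide to a doubly flanked carbon. Ruthenium is stoichiometric. The most serious point is that A8 carries eighteen methyl ethers, whose exhaustive cleavage risks incomplete reaction and diaryl ether scission.
- **Comparison:** On structure, it is better in convergence and worse in the end game; the chosen plan ends with hydrogenolysis and formate methanolysis. On mechanism, both rely on activated SNAr. On step economy, it is equal or better for the central ring but unresolved for the trimers.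

Key step: step 18

## Remarks on the chemistry

- The acetal carbon of every tetrahydropyranyl (THP) ether (9, 12 to 18, 20, 22, 24, 26) and the aminal carbon of 6 are racemic and are lost later; they are left undefined.
- Compounds 28 and 29 map position by position onto 31 and are used without correction. The formyl or formyloxy groups stand at A2, A6, B3, B5, C3, C5, D3, D5, E3, E5, F3 and F5. The benzyloxy groups stand at A4, C4, E4, G3, G4 and G5.
- Rings C and E are taken from 3-fluoro-4-hydroxybenzaldehyde (11). A fluorinated hydroquinone would first require its two hydroxyls to be told apart, which is unreliable.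

## Route

**Step 1**
Reactants: 1 3,4,5-tris(benzyloxy)benzaldehyde
Product: 3 3,4,5-tris(benzyloxy)phenol, via formate ester 2 (not isolated)
Conditions: mCPBA, CH2Cl2, 0 °C to rt; then K2CO3 (cat.), MeOH, rt
Reagents that add atoms: mCPBA, OOC(=O)c1cccc(Cl)c1
Why: Baeyer-Villiger oxidation; the para benzyloxy group should make the aryl group migrate in the Criegee intermediate, and the formate is then transesterified by methanol.

**Step 2**
Reactants: 4 4-fluorophenol
Product: 5 (4-fluorophenoxy)triisopropylsilane
Conditions: TIPSCl, imidazole, DMF, rt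
Reagents that add atoms: triisopropylsilyl chloride, CC(C)[Si](Cl)(C(C)C)C(C)C
Why: Silylation of a phenol; the bulky silyl ether shields both positions ortho to oxygen, so that fluorine alone directs the next step.

**Step 3**
Reactants: 5 (4-fluorophenoxy)triisopropylsilane
Product: 7 2-fluoro-5-[(triisopropylsilyl)oxy]benzene-1,3-dicarbaldehyde, via lithium aminoalkoxide 6 (not isolated)
Conditions: s-BuLi, TMEDA, THF, −78 °C; DMF (1.0 equiv), −78 °C; s-BuLi, −78 °C; DMF; aq. HCl, 0 °C
Reagents that add atoms: N,N-dimethylformamide, CN(C)C=O
Why: Directed ortho-metalation and formylation; sec-butyllithium should remove the proton ortho to fluorine, and the first formyl group stays masked in the flask as aminoalkoxide 6, which tolerates the second lithiation at the other position ortho to fluorine. The mixture is kept below −70 °C so that the ortho-fluoroaryllithiums do not collapse to benzyne.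

**Step 4**
Reactants: 7 2-fluoro-5-[(triisopropylsilyl)oxy]benzene-1,3-dicarbaldehyde
Product: 8 2-fluoro-5-hydroxybenzene-1,3-dicarbaldehyde
Conditions: TBAF, AcOH, THF, 0 °C
Reagents that add atoms: none
Why: Fluoride cleavage of an aryl silyl ether; acetic acid keeps the phenol protonated so that it cannot displace the activated fluoride of a second molecule.

**Step 5**
Reactants: 8 2-fluoro-5-hydroxybenzene-1,3-dicarbaldehyde
Product: 9 2-fluoro-5-(tetrahydro-2H-pyran-2-yloxy)benzene-1,3-dicarbaldehyde (racemic)
Conditions: 3,4-dihydro-2H-pyran, PPTS (cat.), CH2Cl2, rt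
Reagents that add atoms: 3,4-dihydro-2H-pyran, C1=COCCC1
Why: Acid-catalysed acetalisation of the phenol; no base is present, so the fluoride is untouched, and the acetal should withstand carbonate and fluoride in the couplings.

**Step 6**
Reactants: 8 2-fluoro-5-hydroxybenzene-1,3-dicarbaldehyde
Product: 10 5-(benzyloxy)-2-fluorobenzene-1,3-dicarbaldehyde
Conditions: BnBr, K2CO3, acetone, rt
Reagents that add atoms: benzyl bromide, BrCc1ccccc1
Why: Williamson ether synthesis; O-benzylation in acetone should outrun fluoride displacement because the weakly basic phenoxide is a poor SNAr nucleophile and its own ring is deactivated while ionised.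

**Step 7**
Reactants: 11 3-fluoro-4-hydroxybenzaldehyde
Product: 12 3-fluoro-4-(tetrahydro-2H-pyran-2-yloxy)benzaldehyde (racemic)
Conditions: 3,4-dihydro-2H-pyran, PPTS (cat.), CH2Cl2, rt
Reagents that add atoms: 3,4-dihydro-2H-pyran, C1=COCCC1
Why: Acid-catalysed acetalisation of the phenol; this fixes the temporary mask on the oxygen next to fluorine before the second oxygen exists.

**Step 8**
Reactants: 12 3-fluoro-4-(tetrahydro-2H-pyran-2-yloxy)benzaldehyde
Product: 14 3-fluoro-4-(tetrahydro-2H-pyran-2-yloxy)phenol, via formate ester 13 (not isolated)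
Conditions: mCPBA, Na2HPO4, CH2Cl2, 0 °C to rt; then K2CO3 (cat.), MeOH, rt
Reagents that add atoms: mCPBA, OOC(=O)c1cccc(Cl)c1
Why: Baeyer-Villiger oxidation; the para acetal oxygen should favour aryl migration, the phosphate buffer protects the acetal from the acid by-product, and methanolysis frees the phenol.

**Step 9**
Reactants: 14 3-fluoro-4-(tetrahydro-2H-pyran-2-yloxy)phenol
Product: 15 3-fluoro-2,6-bis(hydroxymethyl)-4-(tetrahydro-2H-pyran-2-yloxy)phenol
Conditions: aq. CH2O (37%), NaOH (1 equiv), H2O/THF, rt to 40 °C; neutral work-up
Reagents that add atoms: formaldehyde, C=O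
Why: Lederer-Manasse hydroxymethylation; the phenoxide should react at both free ortho positions because the para position is blocked, and the still unactivated aryl fluoride and the acetal are inert to hydroxide.

**Step 10**
Reactants: 15 3-fluoro-2,6-bis(hydroxymethyl)-4-(tetrahydro-2H-pyran-2-yloxy)phenol
Product: 16 [2-(benzyloxy)-4-fluoro-5-(tetrahydro-2H-pyran-2-yloxy)-1,3-phenylene]dimethanol
Conditions: BnBr, K2CO3, acetone, 56 °C
Reagents that add atoms: benzyl bromide, BrCc1ccccc1
Why: Williamson ether synthesis; carbonate ionises only the phenol, so the two benzylic alcohols should stay free.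

**Step 11**
Reactants: 16 [2-(benzyloxy)-4-fluoro-5-(tetrahydro-2H-pyran-2-yloxy)-1,3-phenylene]dimethanol
Product: 17 2-(benzyloxy)-4-fluoro-5-(tetrahydro-2H-pyran-2-yloxy)benzene-1,3-dicarbaldehyde
Conditions: IBX, EtOAc, 75 °C
Reagents that add atoms: none
Why: Oxidation of benzylic alcohols with 2-iodoxybenzoic acid under neutral conditions; no nucleophile is present when the fluoride becomes activated, and the acetal survives.

**Step 12**
Reactants: 3 3,4,5-tris(benzyloxy)phenol; 9 2-fluoro-5-(tetrahydro-2H-pyran-2-yloxy)benzene-1,3-dicarbaldehyde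
Product: 19 dimer phenol G-F (5-hydroxy-2-[3,4,5-tris(benzyloxy)phenoxy]benzene-1,3-dicarbaldehyde), via THP-protected dimer 18 (not isolated)
Conditions: K2CO3, DMF, rt to 40 °C; extractive work-up; then TsOH·H2O (cat.), THF/H2O, 40 °C
Reagents that add atoms: none
Why: SNAr by addition-elimination; the phenoxide of 3 adds at the C–F carbon of 9, and the Meisenheimer intermediate is stabilised by both ortho formyl groups. Acid hydrolysis of the acetal in crude 18 then frees the F1 hydroxyl.

**Step 13**
Reactants: 19 dimer phenol G-F; 17 2-(benzyloxy)-4-fluoro-5-(tetrahydro-2H-pyran-2-yloxy)benzene-1,3-dicarbaldehyde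
Product: 21 trimer phenol G-F-E (2-(benzyloxy)-4-{3,5-diformyl-4-[3,4,5-tris(benzyloxy)phenoxy]phenoxy}-5-hydroxybenzene-1,3-dicarbaldehyde), via THP-protected trimer 20 (not isolated)
Conditions: K2CO3, DMF, 50 °C; extractive work-up; then TsOH·H2O (cat.), THF/H2O, 40 °C
Reagents that add atoms: none
Why: SNAr; the fluoride of 17 is activated by one ortho and one para formyl group, and the phenoxide of 19 has two free ortho positions. The ether carbon F4 of 19 is deactivated while ring F is a phenoxide, and acetal hydrolysis then frees the E1 hydroxyl.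

**Step 14**
Reactants: 21 trimer phenol G-F-E; 9 2-fluoro-5-(tetrahydro-2H-pyran-2-yloxy)benzene-1,3-dicarbaldehyde
Product: 23 tetramer phenol G-F-E-D (hexaaldehyde, free hydroxyl at D1), via THP-protected tetramer 22 (not isolated)
Conditions: K2CO3, DMF, 50 °C; extractive work-up; then TsOH·H2O (cat.), THF/H2O, 40 °C
Reagents that add atoms: none
Why: SNAr at the doubly formyl-activated fluoride of 9 by the E1 phenoxide, which has one free ortho position; a Smiles-type aryl shift is not expected because F1 has no ortho or para formyl group. Acetal hydrolysis follows.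

**Step 15**
Reactants: 23 tetramer phenol G-F-E-D; 17 2-(benzyloxy)-4-fluoro-5-(tetrahydro-2H-pyran-2-yloxy)benzene-1,3-dicarbaldehyde
Product: 25 pentamer phenol G-F-E-D-C (octaaldehyde, free hydroxyl at C1), via THP-protected pentamer 24 (not isolated)
Conditions: K2CO3, DMF, 50 °C; extractive work-up; then TsOH·H2O (cat.), THF/H2O, 40 °C
Reagents that add atoms: none
Why: SNAr as in step 13; fluoride is a far better nucleofuge than the aryloxides at the internal activated ether carbons, so moderate temperature should keep the reaction at the C–F carbon. Acetal hydrolysis follows.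

**Step 16**
Reactants: 25 pentamer phenol G-F-E-D-C; 9 2-fluoro-5-(tetrahydro-2H-pyran-2-yloxy)benzene-1,3-dicarbaldehyde
Product: 27 hexamer phenol G-F-E-D-C-B (decaaldehyde, free hydroxyl at B1), via THP-protected hexamer 26 (not isolated)
Conditions: K2CO3, DMF, 50 °C; extractive work-up; then TsOH·H2O (cat.), THF/H2O, 40 °C
Reagents that add atoms: none
Why: SNAr as in step 14, followed by acetal hydrolysis that frees the B1 hydroxyl.

**Step 17**
Reactants: 27 hexamer phenol G-F-E-D-C-B; 10 5-(benzyloxy)-2-fluorobenzene-1,3-dicarbaldehyde
Product: 28 hexabenzyl dodecaaldehyde heptamer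
Conditions: K2CO3, DMF, 40 °C
Reagents that add atoms: none
Why: SNAr as in step 12; ring A arrives with its permanent benzyl ether, so no unmasking follows.

**Step 18**
Reactants: 28 hexabenzyl dodecaaldehyde heptamer
Product: 29 hexabenzyl dodecaformate heptamer
Conditions: mCPBA (30 equiv), Na2HPO4, CH2Cl2, 0 to 35 °C, dark
Reagents that add atoms: mCPBA, OOC(=O)c1cccc(Cl)c1
Why: Each formyl group should add the peracid to give a peroxy hemiacetal (Criegee intermediate), in which the aryl carbon shifts to oxygen with loss of 3-chlorobenzoate to give the aryl formate. The closest known reaction type is the Baeyer-Villiger (Dakin-type) oxidation of ortho- or para-aryloxy and alkoxy benzaldehydes made by SNAr from fluorobenzaldehydes, applied here twelve times in one operation. No ring closes and no stereocentre is formed. The step needs aryl rather than hydride migration at every site, and this is secured because each migrating carbon is ortho or para to an ether oxygen that stabilises the developing positive charge. At A2/A6, B3/B5, D3/D5 and F3/F5 that donor is the flanked aryloxy oxygen, and at C3/C5 and E3/E5 it is the benzyloxy oxygen together with an aryloxy oxygen. Each completed migration replaces an acceptor by a weakly donating formyloxy group, so the second formyl group of a ring should react more readily than the first and the oxidation should not stall. The rings must also not be attacked: the formyloxy groups keep the new oxygens masked as esters, and the phosphate buffer suppresses acid-catalysed formate loss and quinone formation. Ring G, the only electron-rich ring present from the start, is the reason for the moderate temperature and the exclusion of light.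

**Step 19**
Reactants: 29 hexabenzyl dodecaformate heptamer
Product: 30 hexabenzyl dodecaphenol heptamer
Conditions: HCl (cat.), MeOH/THF, 0 °C to rt, argon
Reagents that add atoms: none
Why: Acid-catalysed transesterification of aryl formates with methanol; acid is preferred to carbonate so that the twelve new phenols are never present as air-sensitive phenoxides, and benzyl and diaryl ethers are inert.

**Step 20**
Reactants: 30 hexabenzyl dodecaphenol heptamer
Product: 31 target CNP0292517.0
Conditions: H2 (1 atm), Pd/C, THF/MeOH, rt; filtration and evaporation under argon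
Reagents that add atoms: none
Why: Hydrogenolysis of six benzyl aryl ethers under neutral conditions; diaryl ethers and the free phenols should be untouched.

## Compound list

1 | 3,4,5-tris(benzyloxy)benzaldehyde | O=Cc1cc(OCc2ccccc2)c(OCc2ccccc2)c(OCc2ccccc2)c1 | starting material
2 | 3,4,5-tris(benzyloxy)phenyl formate | O=COc1cc(OCc2ccccc2)c(OCc2ccccc2)c(OCc2ccccc2)c1 | intermediate (not isolated)
3 | 3,4,5-tris(benzyloxy)phenol | Oc1cc(OCc2ccccc2)c(OCc2ccccc2)c(OCc2ccccc2)c1 | intermediate
4 | 4-fluorophenol | Oc1ccc(F)cc1 | starting material
5 | (4-fluorophenoxy)triisopropylsilane | CC(C)[Si](Oc1ccc(F)cc1)(C(C)C)C(C)C | intermediate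
6 | lithium (dimethylamino){2-fluoro-5-[(triisopropylsilyl)oxy]phenyl}methanolate (racemic) | [Li+].[O-]C(N(C)C)c1cc(O[Si](C(C)C)(C(C)C)C(C)C)ccc1F | intermediate (not isolated)
7 | 2-fluoro-5-[(triisopropylsilyl)oxy]benzene-1,3-dicarbaldehyde | O=Cc1cc(O[Si](C(C)C)(C(C)C)C(C)C)cc(C=O)c1F | intermediate
8 | 2-fluoro-5-hydroxybenzene-1,3-dicarbaldehyde | O=Cc1cc(O)cc(C=O)c1F | intermediate
9 | 2-fluoro-5-(tetrahydro-2H-pyran-2-yloxy)benzene-1,3-dicarbaldehyde (racemic; block for rings B, D, F) | O=Cc1cc(OC2CCCCO2)cc(C=O)c1F | intermediate
10 | 5-(benzyloxy)-2-fluorobenzene-1,3-dicarbaldehyde (block for ring A) | O=Cc1cc(OCc2ccccc2)cc(C=O)c1F | intermediate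
11 | 3-fluoro-4-hydroxybenzaldehyde | O=Cc1ccc(O)c(F)c1 | starting material
12 | 3-fluoro-4-(tetrahydro-2H-pyran-2-yloxy)benzaldehyde (racemic) | O=Cc1ccc(OC2CCCCO2)c(F)c1 | intermediate
13 | 3-fluoro-4-(tetrahydro-2H-pyran-2-yloxy)phenyl formate (racemic) | O=COc1ccc(OC2CCCCO2)c(F)c1 | intermediate (not isolated)
14 | 3-fluoro-4-(tetrahydro-2H-pyran-2-yloxy)phenol (racemic) | Oc1ccc(OC2CCCCO2)c(F)c1 | intermediate
15 | 3-fluoro-2,6-bis(hydroxymethyl)-4-(tetrahydro-2H-pyran-2-yloxy)phenol (racemic) | OCc1cc(OC2CCCCO2)c(F)c(CO)c1O | intermediate
16 | [2-(benzyloxy)-4-fluoro-5-(tetrahydro-2H-pyran-2-yloxy)-1,3-phenylene]dimethanol (racemic) | OCc1cc(OC2CCCCO2)c(F)c(CO)c1OCc1ccccc1 | intermediate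
17 | 2-(benzyloxy)-4-fluoro-5-(tetrahydro-2H-pyran-2-yloxy)benzene-1,3-dicarbaldehyde (racemic; block for rings C, E) | O=Cc1cc(OC2CCCCO2)c(F)c(C=O)c1OCc1ccccc1 | intermediate
18 | THP-protected dimer G-F: 5-(tetrahydro-2H-pyran-2-yloxy)-2-[3,4,5-tris(benzyloxy)phenoxy]benzene-1,3-dicarbaldehyde (racemic) | C9CCCC(O9)Oc4cc(C=O)c(Oc5cc(OCc6ccccc6)c(OCc6ccccc6)c(OCc6ccccc6)c5)c(C=O)c4 | intermediate (not isolated)
19 | dimer phenol G-F: 5-hydroxy-2-[3,4,5-tris(benzyloxy)phenoxy]benzene-1,3-dicarbaldehyde | Oc4cc(C=O)c(Oc5cc(OCc6ccccc6)c(OCc6ccccc6)c(OCc6ccccc6)c5)c(C=O)c4 | intermediate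
20 | THP-protected trimer G-F-E (tetraaldehyde; THP-oxy at E1, formyl at E3 and E5, benzyloxy at E4, E6–O–F1; racemic) | C9CCCC(O9)Oc4cc(C=O)c(OCc7ccccc7)c(C=O)c4Oc4cc(C=O)c(Oc5cc(OCc6ccccc6)c(OCc6ccccc6)c(OCc6ccccc6)c5)c(C=O)c4 | intermediate (not isolated)
21 | trimer phenol G-F-E: 2-(benzyloxy)-4-{3,5-diformyl-4-[3,4,5-tris(benzyloxy)phenoxy]phenoxy}-5-hydroxybenzene-1,3-dicarbaldehyde | Oc4cc(C=O)c(OCc7ccccc7)c(C=O)c4Oc4cc(C=O)c(Oc5cc(OCc6ccccc6)c(OCc6ccccc6)c(OCc6ccccc6)c5)c(C=O)c4 | intermediate
22 | THP-protected tetramer G-F-E-D (hexaaldehyde; THP-oxy at D1, formyl at D3 and D5, D4–O–E1; racemic) | C9CCCC(O9)Oc3cc(C=O)c(Oc4cc(C=O)c(OCc7ccccc7)c(C=O)c4Oc4cc(C=O)c(Oc5cc(OCc6ccccc6)c(OCc6ccccc6)c(OCc6ccccc6)c5)c(C=O)c4)c(C=O)c3 | intermediate (not isolated)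
23 | tetramer phenol G-F-E-D (hexaaldehyde; free hydroxyl at D1) | Oc3cc(C=O)c(Oc4cc(C=O)c(OCc7ccccc7)c(C=O)c4Oc4cc(C=O)c(Oc5cc(OCc6ccccc6)c(OCc6ccccc6)c(OCc6ccccc6)c5)c(C=O)c4)c(C=O)c3 | intermediate
24 | THP-protected pentamer G-F-E-D-C (octaaldehyde; THP-oxy at C1, formyl at C3 and C5, benzyloxy at C4, C6–O–D1; racemic) | C9CCCC(O9)Oc3cc(C=O)c(OCc8ccccc8)c(C=O)c3Oc3cc(C=O)c(Oc4cc(C=O)c(OCc7ccccc7)c(C=O)c4Oc4cc(C=O)c(Oc5cc(OCc6ccccc6)c(OCc6ccccc6)c(OCc6ccccc6)c5)c(C=O)c4)c(C=O)c3 | intermediate (not isolated)
25 | pentamer phenol G-F-E-D-C (octaaldehyde; free hydroxyl at C1) | Oc3cc(C=O)c(OCc8ccccc8)c(C=O)c3Oc3cc(C=O)c(Oc4cc(C=O)c(OCc7ccccc7)c(C=O)c4Oc4cc(C=O)c(Oc5cc(OCc6ccccc6)c(OCc6ccccc6)c(OCc6ccccc6)c5)c(C=O)c4)c(C=O)c3 | intermediate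
26 | THP-protected hexamer G-F-E-D-C-B (decaaldehyde; THP-oxy at B1, formyl at B3 and B5, B4–O–C1; racemic) | C9CCCC(O9)Oc2cc(C=O)c(Oc3cc(C=O)c(OCc8ccccc8)c(C=O)c3Oc3cc(C=O)c(Oc4cc(C=O)c(OCc7ccccc7)c(C=O)c4Oc4cc(C=O)c(Oc5cc(OCc6ccccc6)c(OCc6ccccc6)c(OCc6ccccc6)c5)c(C=O)c4)c(C=O)c3)c(C=O)c2 | intermediate (not isolated)
27 | hexamer phenol G-F-E-D-C-B (decaaldehyde; free hydroxyl at B1) | Oc2cc(C=O)c(Oc3cc(C=O)c(OCc8ccccc8)c(C=O)c3Oc3cc(C=O)c(Oc4cc(C=O)c(OCc7ccccc7)c(C=O)c4Oc4cc(C=O)c(Oc5cc(OCc6ccccc6)c(OCc6ccccc6)c(OCc6ccccc6)c5)c(C=O)c4)c(C=O)c3)c(C=O)c2 | intermediate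
28 | hexabenzyl dodecaaldehyde heptamer (formyl at A2, A6, B3, B5, C3, C5, D3, D5, E3, E5, F3, F5; benzyloxy at A4, C4, E4, G3, G4, G5) | C(c9ccccc9)Oc1cc(C=O)c(Oc2cc(C=O)c(Oc3cc(C=O)c(OCc8ccccc8)c(C=O)c3Oc3cc(C=O)c(Oc4cc(C=O)c(OCc7ccccc7)c(C=O)c4Oc4cc(C=O)c(Oc5cc(OCc6ccccc6)c(OCc6ccccc6)c(OCc6ccccc6)c5)c(C=O)c4)c(C=O)c3)c(C=O)c2)c(C=O)c1 | intermediate
29 | hexabenzyl dodecaformate heptamer (formyloxy in place of each formyl group of 28) | C(c9ccccc9)Oc1cc(OC=O)c(Oc2cc(OC=O)c(Oc3cc(OC=O)c(OCc8ccccc8)c(OC=O)c3Oc3cc(OC=O)c(Oc4cc(OC=O)c(OCc7ccccc7)c(OC=O)c4Oc4cc(OC=O)c(Oc5cc(OCc6ccccc6)c(OCc6ccccc6)c(OCc6ccccc6)c5)c(OC=O)c4)c(OC=O)c3)c(OC=O)c2)c(OC=O)c1 | intermediate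
30 | hexabenzyl dodecaphenol heptamer (hydroxyl in place of each formyloxy group of 29) | C(c9ccccc9)Oc1cc(O)c(Oc2cc(O)c(Oc3cc(O)c(OCc8ccccc8)c(O)c3Oc3cc(O)c(Oc4cc(O)c(OCc7ccccc7)c(O)c4Oc4cc(O)c(Oc5cc(OCc6ccccc6)c(OCc6ccccc6)c(OCc6ccccc6)c5)c(O)c4)c(O)c3)c(O)c2)c(O)c1 | intermediate
31 | CNP0292517.0, heptaphenyl hexaether with eighteen hydroxyls (rings A to G as in Structural features; achiral) | Oc1cc(O)c(Oc2cc(O)c(Oc3cc(O)c(O)c(O)c3Oc3cc(O)c(Oc4cc(O)c(O)c(O)c4Oc4cc(O)c(Oc5cc(O)c(O)c(O)c5)c(O)c4)c(O)c3)c(O)c2)c(O)c1 | target

## Step count and least certain steps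

Total step count: 20 (17 steps to 28, the key step, 2 steps after it).

Longest linear sequence: 13 steps. From 4 these are steps 2, 3, 4, 5 and 12 to 20. The path from 11 (steps 7 to 11 and 13 to 20) has the same length.

**Step 18 (key step).**
- **Risk:** Hydride may migrate in place of the aryl group at some of the eight formyl groups on rings A, B, D and F, which have a single aryloxy donor and a meta acceptor; this gives carboxylic acids. Over twelve sites, a small loss per site multiplies into an inseparable mixture. Early loss of formate followed by ring oxidation is the second danger, and peracid attack on ring G the third.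
- **Fallback:** It sets out from 28 and returns at 30. Excess MeMgBr in THF at −78 to 0 °C should add to every aldehyde and give the dodeca(1-hydroxyethyl) heptamer F1 as a mixture of diastereomers. Dess-Martin periodinane in CH2Cl2 should oxidise it to the dodecaacetyl heptamer F2. Baeyer-Villiger oxidation of the aryl methyl ketones (mCPBA, cat. CF3CO2H, CH2Cl2, 40 °C) should give the dodecaacetate heptamer F3. Methanolysis (K2CO3, degassed MeOH/THF) should then give 30. In the ketone series only methyl migration competes with aryl migration, and it is far slower. The hydride channel is thus removed, at the price of two extra steps and a slower oxidation.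

**Step 3.**
- **Risk:** The second metalation may be incomplete or misdirected. The aminoalkoxide may direct it towards the position beside the silyl ether, residual DMF may consume the base, or benzyne may form on warming. The result would be mixtures of mono- and dialdehyde.
- **Fallback:** It sets out from 5 and returns at 7. A single lithiation and formylation (s-BuLi, TMEDA, THF, −78 °C; DMF) gives 2-fluoro-5-[(triisopropylsilyl)oxy]benzaldehyde F4. Acetalisation (ethylene glycol, cat. TsOH, toluene, water removal) gives 2-{2-fluoro-5-[(triisopropylsilyl)oxy]phenyl}-1,3-dioxolane F5. A second lithiation ortho to fluorine and formylation gives 3-(1,3-dioxolan-2-yl)-2-fluoro-5-[(triisopropylsilyl)oxy]benzaldehyde F6. Aqueous HCl in THF then releases 7.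

**Step 9.**
- **Risk:** The hydroxymethylphenol may condense with unreacted phenoxide to diarylmethanes, and the second hydroxymethylation at the position between hydroxyl and fluorine may be slow.
- **Fallback:** It sets out from 14 and returns at 17, replacing steps 9 to 11. Ortho-dibromination (NBS, cat. iPr2NH, CH2Cl2, 0 °C) gives 2,6-dibromo-3-fluoro-4-(tetrahydro-2H-pyran-2-yloxy)phenol F7. Benzylation (BnBr, K2CO3, acetone) gives 2-[4-(benzyloxy)-3,5-dibromo-2-fluorophenoxy]tetrahydro-2H-pyran F8. Two bromine-lithium exchanges with n-BuLi at −78 °C in one flask, each quenched with DMF, then give 17; the first formyl group is masked as its aminoalkoxide during the second exchange.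

**Step 15 (and, to a growing degree, steps 16 and 17).**
- **Risk:** Addition to the fluoride of 17 is slowed by its two neighbours. The phenoxide then has time to attack formyl-activated ether carbons of another chain (E6 or D4), causing ether exchange and chain scrambling. This hazard increases with every ring added.
- **Fallback:** It sets out from 23 and returns at 24. Silylation with hexamethyldisilazane gives the trimethylsilyl ether of the tetramer phenol F9. This is coupled with 17 under catalytic CsF in DMF at rt. The fluoride released in each substitution desilylates the next molecule, so free phenoxide never exceeds the catalyst loading and no carbonate is present. The resulting 24 is hydrolysed to 25 as in the route.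

**Step 20.**
- **Risk:** Removal of the six benzyl groups may be incomplete as the product becomes very polar, and the pyrogallol rings may oxidise in air during removal of the catalyst.
- **Fallback:** It sets out from 30 and returns at 31. The benzyl ethers are cleaved with BCl3 and pentamethylbenzene as cation scavenger in CH2Cl2 at −78 °C, followed by methanol quench under argon. This is a Lewis-acid debenzylation with no heterogeneous catalyst to filter, and it makes no new compound (F0).

## Further compounds

F1 | step 18 | dodeca(1-hydroxyethyl) heptamer (each formyl group of 28 as CH(OH)CH3; mixture of diastereomers) | C(c9ccccc9)Oc1cc(C(C)O)c(Oc2cc(C(C)O)c(Oc3cc(C(C)O)c(OCc8ccccc8)c(C(C)O)c3Oc3cc(C(C)O)c(Oc4cc(C(C)O)c(OCc7ccccc7)c(C(C)O)c4Oc4cc(C(C)O)c(Oc5cc(OCc6ccccc6)c(OCc6ccccc6)c(OCc6ccccc6)c5)c(C(C)O)c4)c(C(C)O)c3)c(C(C)O)c2)c(C(C)O)c1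
F2 | step 18 | dodecaacetyl heptamer (each formyl group of 28 as acetyl) | C(c9ccccc9)Oc1cc(C(C)=O)c(Oc2cc(C(C)=O)c(Oc3cc(C(C)=O)c(OCc8ccccc8)c(C(C)=O)c3Oc3cc(C(C)=O)c(Oc4cc(C(C)=O)c(OCc7ccccc7)c(C(C)=O)c4Oc4cc(C(C)=O)c(Oc5cc(OCc6ccccc6)c(OCc6ccccc6)c(OCc6ccccc6)c5)c(C(C)=O)c4)c(C(C)=O)c3)c(C(C)=O)c2)c(C(C)=O)c1
F3 | step 18 | dodecaacetate heptamer (each formyl group of 28 as acetoxy) | C(c9ccccc9)Oc1cc(OC(C)=O)c(Oc2cc(OC(C)=O)c(Oc3cc(OC(C)=O)c(OCc8ccccc8)c(OC(C)=O)c3Oc3cc(OC(C)=O)c(Oc4cc(OC(C)=O)c(OCc7ccccc7)c(OC(C)=O)c4Oc4cc(OC(C)=O)c(Oc5cc(OCc6ccccc6)c(OCc6ccccc6)c(OCc6ccccc6)c5)c(OC(C)=O)c4)c(OC(C)=O)c3)c(OC(C)=O)c2)c(OC(C)=O)c1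
F4 | step 3 | 2-fluoro-5-[(triisopropylsilyl)oxy]benzaldehyde | O=Cc1cc(O[Si](C(C)C)(C(C)C)C(C)C)ccc1F
F5 | step 3 | 2-{2-fluoro-5-[(triisopropylsilyl)oxy]phenyl}-1,3-dioxolane | Fc1ccc(O[Si](C(C)C)(C(C)C)C(C)C)cc1C1OCCO1
F6 | step 3 | 3-(1,3-dioxolan-2-yl)-2-fluoro-5-[(triisopropylsilyl)oxy]benzaldehyde | O=Cc1cc(O[Si](C(C)C)(C(C)C)C(C)C)cc(C2OCCO2)c1F
F7 | step 9 | 2,6-dibromo-3-fluoro-4-(tetrahydro-2H-pyran-2-yloxy)phenol (racemic) | Oc1c(Br)cc(OC2CCCCO2)c(F)c1Br
F8 | step 9 | 2-[4-(benzyloxy)-3,5-dibromo-2-fluorophenoxy]tetrahydro-2H-pyran (racemic) | Brc1cc(OC2CCCCO2)c(F)c(Br)c1OCc1ccccc1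
F9 | step 15 | trimethylsilyl ether of tetramer phenol 23 | C[Si](C)(C)Oc3cc(C=O)c(Oc4cc(C=O)c(OCc7ccccc7)c(C=O)c4Oc4cc(C=O)c(Oc5cc(OCc6ccccc6)c(OCc6ccccc6)c(OCc6ccccc6)c5)c(C=O)c4)c(C=O)c3
F0 | step 20 | none | none
A1 | alternative 1 | 5-bromo-2,3-dihydroxyphenyl 6-fluoro-2,3,4-trimethoxybenzoate | COc1cc(F)c(C(=O)Oc2cc(Br)cc(O)c2O)c(OC)c1OC
A2 | alternative 1 | 8-bromo-6-hydroxy-1,2,3-trimethoxy-11H-dibenzo[b,e][1,4]dioxepin-11-one | COc1cc2Oc3c(O)cc(Br)cc3OC(=O)c2c(OC)c1OC
A3 | alternative 2 | 4-(1-{2,6-dimethoxy-4-[(triisopropylsilyl)oxy]phenoxy}vinyl)-4-hydroxy-2,3-diisopropoxycyclobut-2-en-1-one (racemic) | CC(C)OC1=C(OC(C)C)C(O)(C(=C)Oc2c(OC)cc(O[Si](C(C)C)(C(C)C)C(C)C)cc2OC)C1=O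
A4 | alternative 2 | 5-{2,6-dimethoxy-4-[(triisopropylsilyl)oxy]phenoxy}-2,3-diisopropoxybenzene-1,4-diol | CC(C)Oc1c(O)cc(Oc2c(OC)cc(O[Si](C(C)C)(C(C)C)C(C)C)cc2OC)c(O)c1OC(C)C
A5 | alternative 3 | (cyclopentadienyl)(2,5-dichloro-1,3-dimethoxybenzene)ruthenium hexafluorophosphate, [(C5H5)Ru(C8H8Cl2O2)]PF6 | COc1cc(Cl)cc(OC)c1Cl.[cH-]1cccc1.[Ru+2].F[P-](F)(F)(F)(F)F
A6 | alternative 3 | octa-O-methyl A-B-C trimer phenol (free hydroxyl on ring C next to the B–O–C ether) | COc1cc(OC)c(Oc2cc(OC)c(Oc3cc(OC)c(OC)c(OC)c3O)c(OC)c2)c(OC)c1
A7 | alternative 3 | octa-O-methyl E-F-G trimer phenol (free hydroxyl at E1) | Oc1cc(OC)c(OC)c(OC)c1Oc1cc(OC)c(Oc2cc(OC)c(OC)c(OC)c2)c(OC)c1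
A8 | alternative 3 | octadeca-O-methyl heptamer | COc1cc(OC)c(Oc2cc(OC)c(Oc3cc(OC)c(OC)c(OC)c3Oc3cc(OC)c(Oc4cc(OC)c(OC)c(OC)c4Oc4cc(OC)c(Oc5cc(OC)c(OC)c(OC)c5)c(OC)c4)c(OC)c3)c(OC)c2)c(OC)c1
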